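In this scheme you cannot make a molecule of product without spending a molecule of partner, and the protic impurity spends partner too.

    substrate + free catalyst → catalyst intermediate A (k1 = 110 /M/s)
    partner + catalyst intermediate A → catalyst intermediate B (k2 = 17 /M/s)
    catalyst intermediate B → free catalyst + product (k3 = 3.3 /s)
    partner + protic impurity → quenched reagent (k4 = 0.072 /M/s)
    precatalyst → free catalyst (k5 = 0.0057 /s)

substrate 2.0 M; partner 2.20 M; protic impurity 0.400 M; precatalyst 10 mM; time 6.0 h

* at 6.0 h, what has stopped the reaction, if anything has (the partner has run out first / no working catalyst is left / it is still moving / all of the substrate has reacted)
* part of the substrate gone at 6.0 h
* the product standing at 6.0 h, as a percentage of the substrate charged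

- the reaction counts as stopped when no species that holds the substrate changes by six tenths of a point or more over the second half of the time
- run time (flask): 6.0 h

Turn the question round: for the flask to turn all its substrate into product, the partner would have to cover both claims on it. So follow one molecule of protic impurity. Its one fate is quenching, and with [partner] held at its charge its half-life is 4.38 s. At the charged concentrations the catalytic round is paced by the release of product, its rate-limiting step there, slower than either binding step, so with the whole catalyst working it spends partner at about 0.0330 M/s.

That gives the quantity to carry, the usable partner: the charge of partner minus the charge of protic impurity, here 1.80 M. At that rate the round would take about 54.5 s over this amount, and I expect the impurity to be quenched first because its half-life is shorter than that. Turning all the substrate into product needs usable partner equal to the substrate charge, but this flask falls short of that charge by 0.200 M, which makes the partner the limiting reagent.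

I therefore expect product to stop at 90.0 % of the substrate charged. The catalyst should end parked on substrate as intermediate A, which puts conversion at 90.5 %. Precatalyst activation, with a half-life of 2.03 min, adds minutes, and the 6.0 h allowed is far longer.

The forecast reads the partner has run out first, with 90.5 % conversion and 90 % product, and holds that “The impurity is quenched within tens of seconds”.

The simulated flask gives the partner has run out first, with 90.5 % conversion and 90.0 % product, against the reckoned 90.0 %. At 6.00 h it holds 0.400 M of quenched reagent and 0 % of its partner. In the neighbour flask charged with 0.50 M of substrate, the usable partner is still 1.80 M, which is more than that charge. Subtracting the substrate leaves 59.1 % of the partner's charge, and that neighbour ended with 59 % of its partner and 0 % of its substrate.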